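**Plan**

- Retrosynthesis: the first cut is the C(=O)–CH(OH) bond of the α-ketol bridge, ring A–C(=O)–CH(OH)–CH2–ring B. The carbonyl carbon on ring A (2,4-dihydroxy-3-prenylphenyl) and the neighbouring carbinol carbon are 1,2-related oxygenated carbons of like (acceptor) polarity. The ketone carbon is therefore used with reversed polarity as an aroylsilane, whose Brook carbanion is stabilised by ring A, and joined to the aldehyde carbon of an arylacetaldehyde.
- Further cuts: both aryl–prenyl bonds (aryl anion + prenyl bromide) and the aryl–CH2CH2 bond of ring B (aryl Grignard + ethylene oxide).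
- Forward, ring A piece: 2,4-dihydroxybenzaldehyde → dithiane → bis-MOM ether → C-silylation → ortho-metalation/prenylation → aroylsilane.
- Forward, ring B piece: 2,4-dibromophenol → MOM ether → ortho Br/Li exchange/prenylation → two-carbon homologation → arylacetaldehyde. The two pieces are then joined and deprotected in one acid step; no ring is formed in the route.
- Stereochemistry: the single (R) carbinol centre is created in the union by a chiral TADDOL phosphite (catalyst control) and carried on as its triethylsilyl ether.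

Key step: step 10

Assumption: the TADDOL-derived phosphite is taken as the enantiomer that delivers the (R) silyloxy ketone; the sense is to be checked on a model pair, and either hand of the ligand is available from tartrate.

**Route**

Step 1
Reactants: 1 2,4-dihydroxybenzaldehyde
Product: 2 2-(2,4-dihydroxyphenyl)-1,3-dithiane
Conditions: HS(CH2)3SH, BF3·OEt2 (cat.), AcOH–CHCl3, 0 °C to rt
Reagents that add atoms: 1,3-propanedithiol (SCCCS)
Why: Lewis-acid thioacetalisation (Corey–Seebach dithiane formation) masks the aldehyde as the acyl-anion precursor before any acid-labile group is present; ring closure of the thionium ion by the second thiol should outrun arylation by the electron-rich ring.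

Step 2
Reactants: 2 2-(2,4-dihydroxyphenyl)-1,3-dithiane
Product: 3 2-[2,4-bis(methoxymethoxy)phenyl]-1,3-dithiane
Conditions: MOMCl, i-Pr2NEt, CH2Cl2–DMF, 0 °C to rt
Reagents that add atoms: chloromethyl methyl ether (COCCl)
Why: O-alkylation of both phenols with MOMCl; the thioacetal is inert to base, and MOM serves later as ortho-metalation director and is removable in one acid step.

Step 3
Reactants: 3 2-[2,4-bis(methoxymethoxy)phenyl]-1,3-dithiane
Product: 5 {2-[2,4-bis(methoxymethoxy)phenyl]-1,3-dithian-2-yl}triethylsilane, via 2-lithio-2-[2,4-bis(methoxymethoxy)phenyl]-1,3-dithiane 4 (not isolated)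
Conditions: n-BuLi, THF, −78 to −30 °C; Et3SiCl, −78 °C to rt
Reagents that add atoms: chlorotriethylsilane (CC[Si](Cl)(CC)CC)
Why: The benzylic dithiane C–H (two sulfurs, aryl, ortho-OMOM coordination) is the most acidic site at low temperature; C-silylation of the 2-lithio-1,3-dithiane (Brook–Corey acylsilane synthesis) also blocks this position for the next metalation.

Step 4
Reactants: 5 {2-[2,4-bis(methoxymethoxy)phenyl]-1,3-dithian-2-yl}triethylsilane
Product: 7 {2-[2,4-bis(methoxymethoxy)-3-(3-methylbut-2-en-1-yl)phenyl]-1,3-dithian-2-yl}triethylsilane, via {2-[3-lithio-2,4-bis(methoxymethoxy)phenyl]-1,3-dithian-2-yl}triethylsilane 6 (not isolated)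
Conditions: n-BuLi, TMEDA, THF, 0 °C; CuBr·SMe2 (10 mol %), prenyl bromide, −78 to 0 °C
Reagents that add atoms: prenyl bromide, 1-bromo-3-methylbut-2-ene (CC(C)=CCBr)
Why: Directed ortho-metalation removes the ring C–H flanked by the two OMOM groups (C3), the quaternary silyl dithiane having no acidic C–H left; copper-catalysed allylic substitution at the primary carbon of prenyl bromide should give the linear prenyl arene.

Step 5
Reactants: 7 {2-[2,4-bis(methoxymethoxy)-3-(3-methylbut-2-en-1-yl)phenyl]-1,3-dithian-2-yl}triethylsilane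
Product: 8 [2,4-bis(methoxymethoxy)-3-(3-methylbut-2-en-1-yl)phenyl](triethylsilyl)methanone
Conditions: MeI, CaCO3, MeCN–H2O, 40 °C, dark
Reagents that add atoms: water (O)
Why: Alkylative dithiane hydrolysis (S-methylation, thionium formation, hydration) unmasks the aroylsilane under near-neutral, non-oxidising conditions that should leave the trisubstituted alkene and the MOM acetals untouched.

Step 6
Reactants: 9 2,4-dibromophenol
Product: 10 2,4-dibromo-1-(methoxymethoxy)benzene
Conditions: MOMCl, i-Pr2NEt, CH2Cl2, 0 °C to rt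
Reagents that add atoms: chloromethyl methyl ether (COCCl)
Why: Standard MOM protection of the phenol; the acetal oxygen then directs the selective exchange of the adjacent bromine.

Step 7
Reactants: 10 2,4-dibromo-1-(methoxymethoxy)benzene
Product: 12 4-bromo-1-(methoxymethoxy)-2-(3-methylbut-2-en-1-yl)benzene, via 4-bromo-2-lithio-1-(methoxymethoxy)benzene 11 (not isolated)
Conditions: n-BuLi (1.0 equiv), Et2O, −78 °C; CuBr·SMe2 (10 mol %), prenyl bromide, −78 to 0 °C
Reagents that add atoms: prenyl bromide, 1-bromo-3-methylbut-2-ene (CC(C)=CCBr)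
Why: Bromine–lithium exchange is expected at the bromine ortho to OMOM (chelation and inductive stabilisation of the aryllithium), leaving the para bromine for step 8; copper-catalysed SN2 allylation installs the prenyl group.

Step 8
Reactants: 12 4-bromo-1-(methoxymethoxy)-2-(3-methylbut-2-en-1-yl)benzene
Product: 14 2-[4-(methoxymethoxy)-3-(3-methylbut-2-en-1-yl)phenyl]ethan-1-ol, via [4-(methoxymethoxy)-3-(3-methylbut-2-en-1-yl)phenyl]magnesium bromide 13 (not isolated)
Conditions: Mg, THF, reflux; CuI (10 mol %), ethylene oxide, −30 °C to rt; aq. NH4Cl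
Reagents that add atoms: ethylene oxide, oxirane (C1CO1)
Why: Grignard formation followed by copper-catalysed ring opening of ethylene oxide is a two-carbon homologation to the 2-arylethanol; the Grignard reagent is too weakly basic to deprotonate the benzylic/allylic CH2 of the prenyl group.

Step 9
Reactants: 14 2-[4-(methoxymethoxy)-3-(3-methylbut-2-en-1-yl)phenyl]ethan-1-ol
Product: 15 2-[4-(methoxymethoxy)-3-(3-methylbut-2-en-1-yl)phenyl]acetaldehyde
Conditions: Dess–Martin periodinane, CH2Cl2, 0 °C to rt; used at once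
Reagents that add atoms: none
Why: Dess–Martin oxidation stops at the aldehyde under non-basic conditions, which limits enolisation and aldol reaction of the sensitive arylacetaldehyde.

Step 10
Reactants: 8 [2,4-bis(methoxymethoxy)-3-(3-methylbut-2-en-1-yl)phenyl](triethylsilyl)methanone; 15 2-[4-(methoxymethoxy)-3-(3-methylbut-2-en-1-yl)phenyl]acetaldehyde
Product: 16 (2R)-1-[2,4-bis(methoxymethoxy)-3-(3-methylbut-2-en-1-yl)phenyl]-3-[4-(methoxymethoxy)-3-(3-methylbut-2-en-1-yl)phenyl]-2-[(triethylsilyl)oxy]propan-1-one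
Conditions: TADDOL-derived cyclic phosphite (aryl = 2-FC6H4, 15 mol %, its enantiomer chosen for the (2R) product), n-BuLi (12 mol %), THF, 0 °C to rt, slow addition of 15 (1.5 equiv)
Reagents that add atoms: none
Why: The lithium phosphite adds to the acylsilane carbonyl of 8, a [1,2]-Brook rearrangement gives an α-silyloxy phosphonate carbanion (an acyl anion equivalent stabilised by ring A and P=O), this adds to the aldehyde carbon of 15, and 1,4 O→O silyl transfer with loss of the phosphite releases the α-silyloxy ketone and the catalyst. The closest known reaction type is the metallophosphite-catalysed enantioselective cross silyl benzoin reaction of aryl acylsilanes with aldehydes, with the cyanide-catalysed reaction as its racemic parent. No ring is closed. The new carbinol stereocentre is set in the C–C bond-forming addition, where the C2-symmetric TADDOL backbone on phosphorus differentiates the faces of the carbanion–aldehyde pair (catalyst control; R with the chosen enantiomer). The step needs regioselectivity (which carbon ends as the ketone) and cross- over homo-coupling: only the acylsilane can become the nucleophile and the silyl group ends on the oxygen of the former aldehyde, so one constitution is possible. Enolisation and aldol reaction of 15 are held back by the weakly basic, substoichiometric phosphite, the low temperature and the slow addition.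

Step 11
Reactants: 16 (2R)-1-[2,4-bis(methoxymethoxy)-3-(3-methylbut-2-en-1-yl)phenyl]-3-[4-(methoxymethoxy)-3-(3-methylbut-2-en-1-yl)phenyl]-2-[(triethylsilyl)oxy]propan-1-one
Product: 17 glycybridin C, (2R)-1-[2,4-dihydroxy-3-(3-methylbut-2-en-1-yl)phenyl]-2-hydroxy-3-[4-hydroxy-3-(3-methylbut-2-en-1-yl)phenyl]propan-1-one
Conditions: HCl (ca. 1 M, MeOH–H2O), 0 °C to rt; NaHCO3 quench
Reagents that add atoms: none
Why: Acid-catalysed acetal exchange removes the three MOM ethers and solvolysis cleaves the TES ether in the same operation; dilute acid at low temperature is chosen so that the prenyl groups should not cyclise onto the neighbouring phenols and the α-ketol should not enolise, leaving the stereocentre untouched.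

**Compound list**

1 | 2,4-dihydroxybenzaldehyde | O=Cc1ccc(O)cc1O | starting material
2 | 2-(2,4-dihydroxyphenyl)-1,3-dithiane | Oc1ccc(C2SCCCS2)c(O)c1 | intermediate
3 | 2-[2,4-bis(methoxymethoxy)phenyl]-1,3-dithiane | COCOc1ccc(C2SCCCS2)c(OCOC)c1 | intermediate
4 | 2-lithio-2-[2,4-bis(methoxymethoxy)phenyl]-1,3-dithiane (formed in the flask) | [Li]C1(c2ccc(OCOC)cc2OCOC)SCCCS1 | intermediate
5 | {2-[2,4-bis(methoxymethoxy)phenyl]-1,3-dithian-2-yl}triethylsilane | CC[Si](CC)(CC)C1(c2ccc(OCOC)cc2OCOC)SCCCS1 | intermediate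
6 | {2-[3-lithio-2,4-bis(methoxymethoxy)phenyl]-1,3-dithian-2-yl}triethylsilane (formed in the flask) | CC[Si](CC)(CC)C1(c2ccc(OCOC)c([Li])c2OCOC)SCCCS1 | intermediate
7 | {2-[2,4-bis(methoxymethoxy)-3-(3-methylbut-2-en-1-yl)phenyl]-1,3-dithian-2-yl}triethylsilane | CC[Si](CC)(CC)C1(c2ccc(OCOC)c(CC=C(C)C)c2OCOC)SCCCS1 | intermediate
8 | [2,4-bis(methoxymethoxy)-3-(3-methylbut-2-en-1-yl)phenyl](triethylsilyl)methanone | CC[Si](CC)(CC)C(=O)c1ccc(OCOC)c(CC=C(C)C)c1OCOC | intermediate
9 | 2,4-dibromophenol | Oc1ccc(Br)cc1Br | starting material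
10 | 2,4-dibromo-1-(methoxymethoxy)benzene | COCOc1ccc(Br)cc1Br | intermediate
11 | 4-bromo-2-lithio-1-(methoxymethoxy)benzene (formed in the flask) | [Li]c1cc(Br)ccc1OCOC | intermediate
12 | 4-bromo-1-(methoxymethoxy)-2-(3-methylbut-2-en-1-yl)benzene | COCOc1ccc(Br)cc1CC=C(C)C | intermediate
13 | [4-(methoxymethoxy)-3-(3-methylbut-2-en-1-yl)phenyl]magnesium bromide (formed in the flask) | COCOc1ccc([Mg]Br)cc1CC=C(C)C | intermediate
14 | 2-[4-(methoxymethoxy)-3-(3-methylbut-2-en-1-yl)phenyl]ethan-1-ol | COCOc1ccc(CCO)cc1CC=C(C)C | intermediate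
15 | 2-[4-(methoxymethoxy)-3-(3-methylbut-2-en-1-yl)phenyl]acetaldehyde | COCOc1ccc(CC=O)cc1CC=C(C)C | intermediate
16 | (2R)-1-[2,4-bis(methoxymethoxy)-3-(3-methylbut-2-en-1-yl)phenyl]-3-[4-(methoxymethoxy)-3-(3-methylbut-2-en-1-yl)phenyl]-2-[(triethylsilyl)oxy]propan-1-one | CC(C)=CCc1cc(C[C@@H](O[Si](CC)(CC)CC)C(=O)c2ccc(OCOC)c(CC=C(C)C)c2OCOC)ccc1OCOC | intermediate
17 | glycybridin C, (2R)-1-[2,4-dihydroxy-3-(3-methylbut-2-en-1-yl)phenyl]-2-hydroxy-3-[4-hydroxy-3-(3-methylbut-2-en-1-yl)phenyl]propan-1-one | CC(C)=CCc1cc(C[C@@H](O)C(=O)c2ccc(O)c(CC=C(C)C)c2O)ccc1O | target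

**Step count**

Total steps: 11. Longest linear sequence: 7 (steps 1–5, 10, 11); the ring B branch (steps 6–9) joins at step 10.

**Steps most likely to fail, with fallbacks**

Step 10. The arylacetaldehyde may enolise and undergo aldol self-condensation under the lithium phosphite, the phosphite may add only slowly to the ortho,ortho′-flanked acylsilane carbonyl, or facial selectivity in the addition may be poor. The fallback keeps the same bond but uses stoichiometric dithiane umpolung and sets the stereocentre by reagent-controlled reduction. It sets out from 7: fluoride (TBAF, wet THF) removes the C-silyl group to give 2-[2,4-bis(methoxymethoxy)-3-(3-methylbut-2-en-1-yl)phenyl]-1,3-dithiane F1. Lithiation (n-BuLi, THF, −78 °C), transmetalation with anhydrous CeCl3 to lower the basicity of the nucleophile, and addition to 15 at −78 °C should give the racemic carbinol 1-{2-[2,4-bis(methoxymethoxy)-3-(3-methylbut-2-en-1-yl)phenyl]-1,3-dithian-2-yl}-2-[4-(methoxymethoxy)-3-(3-methylbut-2-en-1-yl)phenyl]ethan-1-ol F2. Parikh–Doering oxidation (SO3·pyridine, DMSO, Et3N) gives the corresponding 2-acyl-1,3-dithiane, 1-{2-[2,4-bis(methoxymethoxy)-3-(3-methylbut-2-en-1-yl)phenyl]-1,3-dithian-2-yl}-2-[4-(methoxymethoxy)-3-(3-methylbut-2-en-1-yl)phenyl]ethan-1-one F3. Corey–Bakshi–Shibata reduction with (S)-Me-CBS and catecholborane, the quaternary dithianyl carbon acting as the large group, should give the (1R)-alcohol, (1R)-1-{2-[2,4-bis(methoxymethoxy)-3-(3-methylbut-2-en-1-yl)phenyl]-1,3-dithian-2-yl}-2-[4-(methoxymethoxy)-3-(3-methylbut-2-en-1-yl)phenyl]ethan-1-ol F4. Silylation (TESCl, imidazole, DMF) gives the (1R)-triethylsilyl ether of that alcohol F5, and hydrolysis of the dithiane with MeI/CaCO3 in aqueous MeCN comes back to the route at 16.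

Step 4. The crowded aryllithium may attack the tertiary (γ) carbon of prenyl bromide, or be quenched by the allylic C–H of the bromide or of the product before alkylation, giving isomer mixtures or recovered 5. The fallback makes the aryl–prenyl bond by cross-coupling instead of alkylation. It sets out from 5: the aryllithium 6 (n-BuLi, TMEDA, THF, 0 °C) is trapped with iodine to give {2-[3-iodo-2,4-bis(methoxymethoxy)phenyl]-1,3-dithian-2-yl}triethylsilane F6. Stille coupling of F6 with tributyl(3-methylbut-2-en-1-yl)stannane (Pd(PPh3)4, CuI, CsF, DMF, 80 °C) should deliver the linear prenyl arene and comes back to the route at 7.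

Step 11. Under protic acid the prenyl groups may cyclise onto the freed ortho phenols (chroman formation), or acid-promoted enolisation may erode the α-ketol stereocentre. The fallback avoids Brønsted acid by acetal exchange to silyl ethers followed by fluoride. It sets out from 16: TMSOTf/2,2′-bipyridyl (CH2Cl2, 0 °C) should convert the three aryl MOM ethers into aryl trimethylsilyl ethers, giving (2R)-1-[3-(3-methylbut-2-en-1-yl)-2,4-bis(trimethylsilyloxy)phenyl]-3-[3-(3-methylbut-2-en-1-yl)-4-(trimethylsilyloxy)phenyl]-2-[(triethylsilyl)oxy]propan-1-one F7. Et3N·3HF (THF–MeCN, 0 °C) then removes all four silyl groups and comes back to the route at 17.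

**Further compounds**

F1 | step 10 | 2-[2,4-bis(methoxymethoxy)-3-(3-methylbut-2-en-1-yl)phenyl]-1,3-dithiane | COCOc1ccc(C2SCCCS2)c(OCOC)c1CC=C(C)C
F2 | step 10 | rac-1-{2-[2,4-bis(methoxymethoxy)-3-(3-methylbut-2-en-1-yl)phenyl]-1,3-dithian-2-yl}-2-[4-(methoxymethoxy)-3-(3-methylbut-2-en-1-yl)phenyl]ethan-1-ol | CC(C)=CCc1cc(CC(O)C2(c3ccc(OCOC)c(CC=C(C)C)c3OCOC)SCCCS2)ccc1OCOC
F3 | step 10 | 1-{2-[2,4-bis(methoxymethoxy)-3-(3-methylbut-2-en-1-yl)phenyl]-1,3-dithian-2-yl}-2-[4-(methoxymethoxy)-3-(3-methylbut-2-en-1-yl)phenyl]ethan-1-one | CC(C)=CCc1cc(CC(=O)C2(c3ccc(OCOC)c(CC=C(C)C)c3OCOC)SCCCS2)ccc1OCOC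
F4 | step 10 | (1R)-1-{2-[2,4-bis(methoxymethoxy)-3-(3-methylbut-2-en-1-yl)phenyl]-1,3-dithian-2-yl}-2-[4-(methoxymethoxy)-3-(3-methylbut-2-en-1-yl)phenyl]ethan-1-ol | CC(C)=CCc1cc(C[C@@H](O)C2(c3ccc(OCOC)c(CC=C(C)C)c3OCOC)SCCCS2)ccc1OCOC
F5 | step 10 | {(1R)-1-{2-[2,4-bis(methoxymethoxy)-3-(3-methylbut-2-en-1-yl)phenyl]-1,3-dithian-2-yl}-2-[4-(methoxymethoxy)-3-(3-methylbut-2-en-1-yl)phenyl]ethoxy}triethylsilane (triethylsilyl ether of F4) | CC(C)=CCc1cc(C[C@@H](O[Si](CC)(CC)CC)C2(c3ccc(OCOC)c(CC=C(C)C)c3OCOC)SCCCS2)ccc1OCOC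
F6 | step 4 | {2-[3-iodo-2,4-bis(methoxymethoxy)phenyl]-1,3-dithian-2-yl}triethylsilane | CC[Si](CC)(CC)C1(c2ccc(OCOC)c(I)c2OCOC)SCCCS1
F7 | step 11 | (2R)-1-[3-(3-methylbut-2-en-1-yl)-2,4-bis(trimethylsilyloxy)phenyl]-3-[3-(3-methylbut-2-en-1-yl)-4-(trimethylsilyloxy)phenyl]-2-[(triethylsilyl)oxy]propan-1-one | CC(C)=CCc1cc(C[C@@H](O[Si](CC)(CC)CC)C(=O)c2ccc(O[Si](C)(C)C)c(CC=C(C)C)c2O[Si](C)(C)C)ccc1O[Si](C)(C)C
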